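**Retrosynthetic overview**

1. Target 15 ⇒ bis-MOM ether 14 (acetal cleavage) ⇒ nitro ketone 13 (C1–NO2 to C1–H by radical denitration).
2. 13 ⇒ acyl imidazole 6 + acyclic γ-nitro ketone 9 + vinylphosphonium salt 10: the aryl C(=O)–C1 bond by C-acylation of the nitronate, then C1–C2 (conjugate addition) and C3=C4 (intramolecular Wittig) in the same flask.
3. 9 ⇒ 6-methylhept-5-en-2-one + β-nitrostyrene (organocatalytic Michael addition sets C5 and C6); 6 ⇒ 3,4,5-trimethoxyphenol (formylation, ortho-demethylation, MOM protection, oxidation, imidazolide).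
4. Ring order: the arene is carried through from the start; the cyclohexene is the only ring made, and it is made in the key step.
5. Enabling feature: C1 of the cyclohexene is the sp3 ring carbon that is alpha to the exocyclic aryl C=O and bears H; it lies next to benzylic C6 and, through C6–C5, three bonds from C4, the methyl-bearing alkene carbon. A nitro group on C1 therefore makes it a carbanion that can be acylated, then annulated onto a C4 methyl ketone, and finally leaves as a radical.

Key step: step 7

Remark: ring locants are C1 (aroyl-bearing carbon), C3=C4 (alkene, CH3 on C4), C5 (prenyl) and C6 (phenyl); the sense of induction in step 6 is assumed to follow the known behaviour of hydrogen-bond-directing pyrrolidine catalysts with nitroalkenes, and the (R)-catalyst is chosen on that basis.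

**Route**

Step 1
Reactants: 1 3,4,5-trimethoxyphenol
Product: 2 6-hydroxy-2,3,4-trimethoxybenzaldehyde
Conditions: MgCl2, Et3N, (CH2O)n, MeCN, reflux; 1 M HCl
Reagents that add atoms: paraformaldehyde (formaldehyde), C=O
Why: Magnesium-mediated ortho-formylation of a phenol (Casnati–Skattebøl reaction), in which the magnesium phenoxide delivers formaldehyde to an ortho carbon and a second formaldehyde oxidises the benzylic alkoxide; both ortho positions of 1 are equivalent and the para position is blocked, so only one aldehyde can form.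

Step 2
Reactants: 2 6-hydroxy-2,3,4-trimethoxybenzaldehyde
Product: 3 2,6-dihydroxy-3,4-dimethoxybenzaldehyde
Conditions: BCl3 (2.5 equiv), CH2Cl2, −20 °C to rt; H2O
Reagents that add atoms: none
Why: Chelation-controlled aryl methyl ether cleavage, in which boron held by the formyl oxygen cleaves only the methoxy group ortho to the carbonyl, so the 3- and 4-methoxy groups should stay.

Step 3
Reactants: 3 2,6-dihydroxy-3,4-dimethoxybenzaldehyde
Product: 4 3,4-dimethoxy-2,6-bis(methoxymethoxy)benzaldehyde
Conditions: NaH, MOMCl, DMF, 0 °C to rt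
Reagents that add atoms: chloromethyl methyl ether, COCCl
Why: Williamson-type MOM protection, in which both phenoxides (freed from their hydrogen bond to the aldehyde by NaH in DMF) are alkylated, masking the acidic OH groups for the base-mediated key step.

Step 4
Reactants: 4 3,4-dimethoxy-2,6-bis(methoxymethoxy)benzaldehyde
Product: 5 3,4-dimethoxy-2,6-bis(methoxymethoxy)benzoic acid
Conditions: NaClO2, NaH2PO4, 2-methylbut-2-ene, t-BuOH/H2O, rt
Reagents that add atoms: sodium chlorite, [Na+].[O-]Cl=O
Why: Pinnick oxidation converts the hindered aldehyde to the acid in a weakly acidic buffer that MOM acetals tolerate, while 2-methylbut-2-ene traps hypochlorous acid before it can chlorinate the electron-rich ring.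

Step 5
Reactants: 5 3,4-dimethoxy-2,6-bis(methoxymethoxy)benzoic acid
Product: 6 [3,4-dimethoxy-2,6-bis(methoxymethoxy)phenyl](1H-imidazol-1-yl)methanone
Conditions: CDI, THF, rt to 40 °C
Reagents that add atoms: 1,1'-carbonyldiimidazole, O=C(n1ccnc1)n1ccnc1
Why: Acyl imidazole formation with carbonyldiimidazole runs under neutral conditions with loss of CO2, spares the MOM acetals, and gives an acyl donor whose leaving group is basic enough to deprotonate the product of the key step.

Step 6
Reactants: 7 6-methylhept-5-en-2-one; 8 (E)-(2-nitroethenyl)benzene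
Product: 9 (3R)-6-methyl-3-[(1S)-2-nitro-1-phenylethyl]hept-5-en-2-one
Conditions: (R)-N-(pyrrolidin-2-ylmethyl)trifluoromethanesulfonamide (15 mol%), 7 (5 equiv), i-PrOH, 0 °C to rt
Reagents that add atoms: none
Why: Enamine-catalysed asymmetric Michael addition of a ketone to a nitroalkene, in which the more substituted (E)-enamine of 7 attacks the nitroalkene hydrogen-bonded to the sulfonamide N–H on one face only; the synclinal approach should give the syn adduct and the (R)-catalyst should set both new centres as (3R,1'S), which become C5 and C6 of the target.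

Step 7
Reactants: 9 (3R)-6-methyl-3-[(1S)-2-nitro-1-phenylethyl]hept-5-en-2-one; 6 [3,4-dimethoxy-2,6-bis(methoxymethoxy)phenyl](1H-imidazol-1-yl)methanone; 10 ethenyl(triphenyl)phosphonium bromide
Product: 13 [3,4-dimethoxy-2,6-bis(methoxymethoxy)phenyl][(5R,6S)-4-methyl-5-(3-methylbut-2-en-1-yl)-1-nitro-6-phenylcyclohex-3-en-1-yl]methanone (both C1 epimers), via potassium salt of acyclic alpha-nitro ketone 11 (not isolated), via phosphonium ylide 12 (not isolated)
Conditions: t-BuOK (1.0 equiv), THF/DMSO 4:1, 0 °C; 6 (1.1 equiv), 0 to 40 °C; then 10 (2.2 equiv), 60 °C, one pot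
Reagents that add atoms: none
Why: Proposed new method: the potassium nitronate of 9 (t-BuOK removes only the CH2NO2 proton) is C-acylated by acyl imidazole 6, any O-acyl nitronate returning its acyl group through imidazole, and the product is drained as the doubly stabilised carbanion 11, which is how the aryl C(=O)–C1 bond is made; the closest known reaction type is the C-acylation of primary nitronates with N-acylimidazoles and N-acylbenzotriazoles. Carbanion 11 then adds to vinylphosphonium salt 10 and the resulting ylide 12 olefinates the methyl ketone, the closest known types being the vinylphosphonium annulation of stabilised carbanions (conjugate addition, then intramolecular Wittig reaction) and the Michael addition of alpha-nitro ketones to enones. The cyclohexene is closed stepwise and polar, first the C1–C2 bond by intermolecular conjugate addition, then the C3=C4 bond by a six-membered Wittig ring closure through an oxaphosphetane, a formal (4+2) annulation of the C1–C6–C5–C4 chain of 11 onto the two vinyl carbons of 10. The only new stereocentre is the quaternary nitro-bearing C1, whose configuration does not matter because step 8 planarises it, while C5 and C6 come from 9 untouched since no base able to enolise the ketone remains once the nitronate has formed. The step needs C- over O-acylation, reaction of the ylide with one of two ketones, and one alkene position: the first is thermodynamic (anion 11 is the sink), the second is secured because the methyl ketone is reached through a six-membered ring whereas the doubly ortho-substituted aryl ketone would need a four-membered one, and the third is fixed by the position of that carbonyl carbon, which becomes C4.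

Step 8
Reactants: 13 [3,4-dimethoxy-2,6-bis(methoxymethoxy)phenyl][(5R,6S)-4-methyl-5-(3-methylbut-2-en-1-yl)-1-nitro-6-phenylcyclohex-3-en-1-yl]methanone
Product: 14 [3,4-dimethoxy-2,6-bis(methoxymethoxy)phenyl][(1R,5R,6R)-4-methyl-5-(3-methylbut-2-en-1-yl)-6-phenylcyclohex-3-en-1-yl]methanone
Conditions: Bu3SnH (5 equiv, 0.5 M), AIBN (0.2 equiv), toluene, 90 °C
Reagents that add atoms: none
Why: Radical denitration of a tertiary alpha-nitro ketone with tributyltin hydride, in which the stannyl radical adds to the nitro group, the C1–N bond breaks to a ketone-stabilised planar radical, and this radical should take hydrogen from Sn–H along the axial direction of the half-chair that keeps the C6 phenyl and C5 prenyl groups pseudo-equatorial, placing the aroyl group equatorial and trans to phenyl (1R), with the high stannane concentration outrunning cyclisation onto the prenyl double bond.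

Step 9
Reactants: 14 [3,4-dimethoxy-2,6-bis(methoxymethoxy)phenyl][(1R,5R,6R)-4-methyl-5-(3-methylbut-2-en-1-yl)-6-phenylcyclohex-3-en-1-yl]methanone
Product: 15 (2,6-dihydroxy-3,4-dimethoxyphenyl)[(1R,5R,6R)-4-methyl-5-(3-methylbut-2-en-1-yl)-6-phenylcyclohex-3-en-1-yl]methanone
Conditions: 2 M aq. HCl/MeOH (1:5), rt to 40 °C
Reagents that add atoms: none
Why: Acid-catalysed methanolysis of the two aryl MOM acetals, which the ortho carbonyl group activates, should proceed under conditions too mild to hydrate the trisubstituted alkenes or enolise C1, so the three stereocentres are kept.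

**Compound list**

1 | 3,4,5-trimethoxyphenol | COc1cc(O)cc(OC)c1OC | starting material
2 | 6-hydroxy-2,3,4-trimethoxybenzaldehyde | COc1cc(O)c(C=O)c(OC)c1OC | intermediate
3 | 2,6-dihydroxy-3,4-dimethoxybenzaldehyde | COc1cc(O)c(C=O)c(O)c1OC | intermediate
4 | 3,4-dimethoxy-2,6-bis(methoxymethoxy)benzaldehyde | COCOc1cc(OC)c(OC)c(OCOC)c1C=O | intermediate
5 | 3,4-dimethoxy-2,6-bis(methoxymethoxy)benzoic acid | COCOc1cc(OC)c(OC)c(OCOC)c1C(=O)O | intermediate
6 | [3,4-dimethoxy-2,6-bis(methoxymethoxy)phenyl](1H-imidazol-1-yl)methanone | COCOc1cc(OC)c(OC)c(OCOC)c1C(=O)n1ccnc1 | intermediate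
7 | 6-methylhept-5-en-2-one | CC(=O)CCC=C(C)C | starting material
8 | (E)-(2-nitroethenyl)benzene (trans-β-nitrostyrene) | [O-][N+](=O)/C=C/c1ccccc1 | starting material
9 | (3R)-6-methyl-3-[(1S)-2-nitro-1-phenylethyl]hept-5-en-2-one | CC(=O)[C@H](CC=C(C)C)[C@H](C[N+](=O)[O-])c1ccccc1 | intermediate
10 | ethenyl(triphenyl)phosphonium bromide | C=C[P+](c1ccccc1)(c1ccccc1)c1ccccc1.[Br-] | starting material
11 | (3S,4R)-4-acetyl-1-[3,4-dimethoxy-2,6-bis(methoxymethoxy)phenyl]-7-methyl-2-nitro-3-phenyloct-6-en-1-one (C2 epimers; present as its potassium salt, not isolated) | CC(=O)[C@H](CC=C(C)C)[C@H](C([N+](=O)[O-])C(=O)c1c(OCOC)cc(OC)c(OC)c1OCOC)c1ccccc1 | intermediate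
12 | (3S,4R)-4-acetyl-1-[3,4-dimethoxy-2,6-bis(methoxymethoxy)phenyl]-7-methyl-2-nitro-3-phenyl-2-[2-(triphenyl-λ5-phosphanylidene)ethyl]oct-6-en-1-one (C2 epimers, not isolated) | CC(=O)[C@H](CC=C(C)C)[C@H](C(CC=P(c1ccccc1)(c1ccccc1)c1ccccc1)([N+](=O)[O-])C(=O)c1c(OCOC)cc(OC)c(OC)c1OCOC)c1ccccc1 | intermediate
13 | [3,4-dimethoxy-2,6-bis(methoxymethoxy)phenyl][(5R,6S)-4-methyl-5-(3-methylbut-2-en-1-yl)-1-nitro-6-phenylcyclohex-3-en-1-yl]methanone (both C1 epimers; the 6S descriptor reflects only the CIP priority of the nitro-bearing carbon) | COCOc1cc(OC)c(OC)c(OCOC)c1C(=O)C1([N+](=O)[O-])CC=C(C)[C@H](CC=C(C)C)[C@H]1c1ccccc1 | intermediate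
14 | [3,4-dimethoxy-2,6-bis(methoxymethoxy)phenyl][(1R,5R,6R)-4-methyl-5-(3-methylbut-2-en-1-yl)-6-phenylcyclohex-3-en-1-yl]methanone | COCOc1cc(OC)c(OC)c(OCOC)c1C(=O)[C@@H]1CC=C(C)[C@H](CC=C(C)C)[C@H]1c1ccccc1 | intermediate
15 | (2,6-dihydroxy-3,4-dimethoxyphenyl)[(1R,5R,6R)-4-methyl-5-(3-methylbut-2-en-1-yl)-6-phenylcyclohex-3-en-1-yl]methanone | COc1cc(O)c(C(=O)[C@@H]2CC=C(C)[C@H](CC=C(C)C)[C@H]2c2ccccc2)c(O)c1OC | target

**Step count and risks**

Total step count: 9. Longest linear sequence: 8 (steps 1–5, then 7–9).

Steps most likely to fail: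

1. Step 7 (proposed new method). The hindered, weakly nucleophilic anion 11 may add too slowly to the vinylphosphonium salt, or the acyl group may be lost again by retro-Claisen cleavage once C1 is quaternary. The fallback uses known chemistry, sets out from 9 and returns at 13. Wittig methylenation of the methyl ketone of 9 (Ph3P=CH2 in excess, the first equivalent parking the nitro group as its nitronate) should give (3R)-2,6-dimethyl-3-[(1S)-2-nitro-1-phenylethyl]hepta-1,5-diene F1. A Henry reaction of F1 with aldehyde 4 (DBU, THF) makes the aryl C–C1 bond at the alcohol level and should give (3S,4R)-1-[3,4-dimethoxy-2,6-bis(methoxymethoxy)phenyl]-7-methyl-2-nitro-3-phenyl-4-(prop-1-en-2-yl)oct-6-en-1-ol F2. Dess–Martin oxidation should give the alpha-nitro ketone (3S,4R)-1-[3,4-dimethoxy-2,6-bis(methoxymethoxy)phenyl]-7-methyl-2-nitro-3-phenyl-4-(prop-1-en-2-yl)oct-6-en-1-one F3. Palladium-catalysed Tsuji–Trost allylation (allyl methyl carbonate, Pd(PPh3)4) should give (3S,4R)-1-[3,4-dimethoxy-2,6-bis(methoxymethoxy)phenyl]-7-methyl-2-nitro-3-phenyl-2-(prop-2-en-1-yl)-4-(prop-1-en-2-yl)oct-6-en-1-one F4. Ring-closing metathesis between the allyl and isopropenyl groups (second-generation ruthenium benzylidene catalyst, CH2Cl2, 40 °C) closes the same C3=C4 bond and returns 13.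

2. Step 8. Hydrogen-atom transfer to the planar C1 radical may show poor facial selectivity, or the radical may cyclise onto the prenyl alkene. The fallback sets out from 9 and returns at 14; it brings the aroyl group in last, onto a C1 radical, anti to the neighbouring phenyl group. The nitronate of 9 is annulated directly with 10 (t-BuOK, THF; conjugate addition, then intramolecular Wittig) to give (5S,6R)-1-methyl-6-(3-methylbut-2-en-1-yl)-4-nitro-5-phenylcyclohex-1-ene F5. Zinc in acetic acid reduces the nitro group to (5R,6S)-4-methyl-5-(3-methylbut-2-en-1-yl)-6-phenylcyclohex-3-en-1-amine F6. Condensation with 2,4,6-triphenylpyrylium tetrafluoroborate gives 1-[(5R,6S)-4-methyl-5-(3-methylbut-2-en-1-yl)-6-phenylcyclohex-3-en-1-yl]-2,4,6-triphenylpyridinium tetrafluoroborate F7. Acid 5 is converted into pyridin-2-yl 3,4-dimethoxy-2,6-bis(methoxymethoxy)benzoate F8 (2-hydroxypyridine, DCC). Nickel-catalysed reductive deaminative acylation of F7 with F8 (NiBr2·dme, terpyridine ligand, Mn, NMP) should give 14, the acyl–nickel species capturing the C1 radical trans to phenyl.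

3. Step 6. The enamine may form at the methyl group instead of the methylene group (poor site selectivity), and an acyclic ketone may give lower enantioselectivity. The fallback sets out from 8 and returns at 9; it uses an aldehyde donor with a single enolisable position. 5-Methylhex-4-enal adds to 8 under (S)-α,α-diphenylprolinol trimethylsilyl ether catalysis to give (2R)-5-methyl-2-[(1S)-2-nitro-1-phenylethyl]hex-4-enal F9. Methyltitanium triisopropoxide adds to the aldehyde without touching the nitro group to give (3R)-6-methyl-3-[(1S)-2-nitro-1-phenylethyl]hept-5-en-2-ol F10 (C2 epimers). Dess–Martin oxidation returns 9.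

**Further compounds**

F1 | step 7 | (3R)-2,6-dimethyl-3-[(1S)-2-nitro-1-phenylethyl]hepta-1,5-diene | C=C(C)[C@H](CC=C(C)C)[C@H](C[N+](=O)[O-])c1ccccc1
F2 | step 7 | (3S,4R)-1-[3,4-dimethoxy-2,6-bis(methoxymethoxy)phenyl]-7-methyl-2-nitro-3-phenyl-4-(prop-1-en-2-yl)oct-6-en-1-ol (C1 and C2 epimers) | C=C(C)[C@H](CC=C(C)C)[C@H](C([N+](=O)[O-])C(O)c1c(OCOC)cc(OC)c(OC)c1OCOC)c1ccccc1
F3 | step 7 | (3S,4R)-1-[3,4-dimethoxy-2,6-bis(methoxymethoxy)phenyl]-7-methyl-2-nitro-3-phenyl-4-(prop-1-en-2-yl)oct-6-en-1-one (C2 epimers) | C=C(C)[C@H](CC=C(C)C)[C@H](C([N+](=O)[O-])C(=O)c1c(OCOC)cc(OC)c(OC)c1OCOC)c1ccccc1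
F4 | step 7 | (3S,4R)-1-[3,4-dimethoxy-2,6-bis(methoxymethoxy)phenyl]-7-methyl-2-nitro-3-phenyl-2-(prop-2-en-1-yl)-4-(prop-1-en-2-yl)oct-6-en-1-one (C2 epimers) | C=C(C)[C@H](CC=C(C)C)[C@H](C(CC=C)([N+](=O)[O-])C(=O)c1c(OCOC)cc(OC)c(OC)c1OCOC)c1ccccc1
F5 | step 8 | (5S,6R)-1-methyl-6-(3-methylbut-2-en-1-yl)-4-nitro-5-phenylcyclohex-1-ene (C4 epimers) | [O-][N+](=O)C1CC=C(C)[C@H](CC=C(C)C)[C@H]1c1ccccc1
F6 | step 8 | (5R,6S)-4-methyl-5-(3-methylbut-2-en-1-yl)-6-phenylcyclohex-3-en-1-amine (C1 epimers) | NC1CC=C(C)[C@H](CC=C(C)C)[C@H]1c1ccccc1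
F7 | step 8 | 1-[(5R,6S)-4-methyl-5-(3-methylbut-2-en-1-yl)-6-phenylcyclohex-3-en-1-yl]-2,4,6-triphenylpyridinium tetrafluoroborate (C1 epimers) | c1ccc(cc1)-c1cc(-c2ccccc2)[n+](C2CC=C(C)[C@H](CC=C(C)C)[C@H]2c2ccccc2)c(-c2ccccc2)c1.F[B-](F)(F)F
F8 | step 8 | pyridin-2-yl 3,4-dimethoxy-2,6-bis(methoxymethoxy)benzoate | COCOc1cc(OC)c(OC)c(OCOC)c1C(=O)Oc1ccccn1
F9 | step 6 | (2R)-5-methyl-2-[(1S)-2-nitro-1-phenylethyl]hex-4-enal | O=C[C@H](CC=C(C)C)[C@H](C[N+](=O)[O-])c1ccccc1
F10 | step 6 | (3R)-6-methyl-3-[(1S)-2-nitro-1-phenylethyl]hept-5-en-2-ol (C2 epimers) | CC(O)[C@H](CC=C(C)C)[C@H](C[N+](=O)[O-])c1ccccc1
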